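**Retrosynthetic overview**

- The target is a flavanone (rings A, C, B) joined by a ring B–ring F biaryl bond to a flavone (rings D, E, F). The last operations are global debenzylation and conversion of C4 from a methoxy-bearing carbon to the ketone.
- The strategy rests on flavanone ring C: O1 and C4 both sit on phloroglucinol ring A (at C8a and C4a) and C2 carries the para-oxygenated aryl ring B. Cutting O1–C2 and C3–C4 therefore gives a C4-methoxy ortho-quinone methide of ring A (from a salicylaldehyde and trimethyl orthoformate) and the vinyl group of a para-benzyloxystyrene.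
- That styrene already carries the whole benzylated flavone. It comes from a biaryl aldehyde by Wittig methylenation, and the biaryl bond from Suzuki coupling of a 3'-iodoflavone with a formylaryl boronate.
- The iodoflavone comes from a chalcone (Claisen–Schmidt condensation, then oxidative cyclisation); 4-(benzyloxy)-3-iodobenzaldehyde feeds both biaryl halves.
- Ring order: flavone ring E first, then the biaryl bond, and flavanone ring C last, in the step that sets C2.

Key step: step 9

Assumption: the sense of induction of the chiral acid cannot be foretold for this substrate pair. The catalyst enantiomer that leads to the 2S series is chosen by trial. The C4 epimer ratio of 16 and 17 is immaterial because C4 becomes the ketone.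

**Route**

Step 1
Reactants: 1 4-hydroxy-3-iodobenzaldehyde; 2 benzyl bromide
Product: 3 4-(benzyloxy)-3-iodobenzaldehyde
Conditions: BnBr, K2CO3, DMF, rt
Reagents that add atoms: benzyl bromide 2, BrCc1ccccc1
Why: Williamson ether synthesis; the acidic phenol (ortho-iodo, para-formyl) should be O-benzylated cleanly.

Step 2
Reactants: 3 4-(benzyloxy)-3-iodobenzaldehyde
Product: 4 4-(benzyloxy)-3-(4,4,5,5-tetramethyl-1,3,2-dioxaborolan-2-yl)benzaldehyde
Conditions: B2pin2, PdCl2(dppf) (3 mol %), KOAc, 1,4-dioxane, 85 °C
Reagents that add atoms: bis(pinacolato)diboron, CC1(C)OB(OC1(C)C)B1OC(C)(C)C(C)(C)O1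
Why: Miyaura borylation of an aryl iodide; the aldehyde and the benzyl ether are tolerated and the weak acetate base should suppress homocoupling.

Step 3
Reactants: 5 2,4,6-trihydroxyacetophenone; 2 benzyl bromide
Product: 6 2-hydroxy-4,6-bis(benzyloxy)acetophenone
Conditions: BnBr (2.1 equiv), K2CO3, DMF, rt to 50 °C
Reagents that add atoms: benzyl bromide 2, BrCc1ccccc1
Why: Williamson etherification; with two equivalents of bromide the 4-OH and one ortho-OH should be alkylated while the remaining ortho-OH, hydrogen-bonded to the ketone, stays free.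

Step 4
Reactants: 6 2-hydroxy-4,6-bis(benzyloxy)acetophenone; 3 4-(benzyloxy)-3-iodobenzaldehyde
Product: 7 (E)-2'-hydroxy-4,4',6'-tris(benzyloxy)-3-iodochalcone
Conditions: KOH (aq.), EtOH/THF, rt
Reagents that add atoms: none
Why: Claisen–Schmidt aldol condensation of the methyl ketone enolate with a non-enolisable aldehyde; E1cB dehydration should give the E-enone.

Step 5
Reactants: 7 (E)-2'-hydroxy-4,4',6'-tris(benzyloxy)-3-iodochalcone
Product: 8 4',5,7-tris(benzyloxy)-3'-iodoflavone
Conditions: I2 (10 mol %), DMSO, 120 °C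
Reagents that add atoms: none
Why: iodine-catalysed oxidative cyclisation of a 2'-hydroxychalcone (oxa-Michael closure, then dehydrogenation with DMSO as terminal oxidant); the aryl iodide and benzyl ethers should be inert while iodine stays catalytic.

Step 6
Reactants: 8 4',5,7-tris(benzyloxy)-3'-iodoflavone; 4 4-(benzyloxy)-3-(4,4,5,5-tetramethyl-1,3,2-dioxaborolan-2-yl)benzaldehyde
Product: 9 4-(benzyloxy)-3-{2-(benzyloxy)-5-[5,7-bis(benzyloxy)-4-oxo-4H-chromen-2-yl]phenyl}benzaldehyde
Conditions: PdCl2(dppf) (5 mol %), K3PO4, 1,4-dioxane/H2O, 85 °C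
Reagents that add atoms: none
Why: Suzuki–Miyaura coupling of an aryl iodide with an aryl pinacol boronate; each partner has one ortho substituent, and the phosphate base should spare the pyranone and the aldehyde.

Step 7
Reactants: 9 4-(benzyloxy)-3-{2-(benzyloxy)-5-[5,7-bis(benzyloxy)-4-oxo-4H-chromen-2-yl]phenyl}benzaldehyde
Product: 10 5,7-bis(benzyloxy)-2-{4-(benzyloxy)-3-[2-(benzyloxy)-5-vinylphenyl]phenyl}-4H-chromen-4-one
Conditions: Ph3PCH3Br, KOtBu (slight deficit), THF, 0 °C; then 9, 0 °C to rt
Reagents that add atoms: methyltriphenylphosphonium bromide, C[P+](c1ccccc1)(c1ccccc1)c1ccccc1.[Br-]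
Why: Wittig methylenation; the aldehyde is far more electrophilic than the vinylogous-ester carbonyl of the 2-arylchromenone, which the preformed ylide should leave untouched at 0 °C.

Step 8
Reactants: 11 2,4,6-trihydroxybenzaldehyde; 2 benzyl bromide
Product: 12 2-hydroxy-4,6-bis(benzyloxy)benzaldehyde
Conditions: BnBr (2.05 equiv), K2CO3, DMF, rt
Reagents that add atoms: benzyl bromide 2, BrCc1ccccc1
Why: Williamson etherification; as in step 3, the ortho-OH chelated to the carbonyl should resist the third alkylation.

Step 9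
Reactants: 12 2-hydroxy-4,6-bis(benzyloxy)benzaldehyde; 13 trimethyl orthoformate; 10 5,7-bis(benzyloxy)-2-{4-(benzyloxy)-3-[2-(benzyloxy)-5-vinylphenyl]phenyl}-4H-chromen-4-one
Product: 16 (2S,4S)-2,4-cis-4-methoxyflavan hexabenzyl ether, via dimethyl acetal 14 (not isolated), via methoxy ortho-quinone methide 15 (not isolated)
Conditions: 12 (1.3 equiv, slow addition), HC(OMe)3 (3 equiv), 3,3'-bis(2,4,6-triisopropylphenyl)-BINOL N-triflylphosphoramide (10 mol %, used as whichever enantiomer delivers the 2S product), CH2Cl2, −40 °C; Et3N quench at −40 °C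
Reagents that add atoms: trimethyl orthoformate 13, COC(OC)OC
Why: Proposed new method: acid-catalysed exchange with the orthoformate turns 12 into acetal 14, which loses methanol to give 15 in its O-protonated form, a 2-hydroxyaryl oxocarbenium ion hydrogen-bonded in a contact ion pair with the chiral phosphoramide anion; the CH2 terminus of the vinyl group of 10 bonds to the carbenium carbon (C3–C4) while positive charge grows on the carbon next to the para-benzyloxyaryl ring, onto which the ring A oxygen then closes (O1–C2). The closest known reactions are the acid-promoted three-component [4+2] of salicylaldehydes, orthoformates and styrenes giving 2,4-cis-4-alkoxy-2-arylchromans, and the chiral phosphoric acid or N-triflylphosphoramide catalysed [4+2] of ortho-quinone methides from ortho-hydroxybenzyl alcohols with styrenes; untested is enantiocontrol over an acetal-derived alkoxy quinone methide with a styrene that carries a basic flavone. Ring C is closed by an intermolecular, asynchronous inverse-demand oxa-[4+2] cycloaddition, the C–C bond first and the six-membered O–C closure second. The anion should shield one face of the carbenium carbon and so fix C4, and the endo placement of the aryl group relative to the methoxy group (or, if the addition is stepwise, equatorial closure onto the cation) should relay this to C2 as the 2,4-cis isomer; only C2 has to last, since C4 is erased in steps 10 and 11. Regiochemistry comes from the para-benzyloxy group, which makes CH2 the nucleophilic alkene terminus; the step also needs the styrene to outrun Friedel–Crafts attack on ring A of 12 and 16 and needs the C2–O bond not to re-ionise, which slow addition of 12, −40 °C and an amine quench before warming are meant to secure.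

Step 10
Reactants: 16 (2S,4S)-2,4-cis-4-methoxyflavan hexabenzyl ether
Product: 17 (2S)-flavan-4-ol hexabenzyl ether (C4 epimers)
Conditions: PPTS (0.2 equiv), THF/H2O (5:1), rt to 40 °C
Reagents that add atoms: water, O
Why: acid-catalysed SN1 solvolysis of the benzylic methyl ether; C4 should ionise easily as a 2,4,6-trioxygenated benzyl cation and be captured by water, while the C2–O bond lacks such stabilisation and should hold at pyridinium-level acidity, so C2 is untouched.

Step 11
Reactants: 17 (2S)-flavan-4-ol hexabenzyl ether (C4 epimers)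
Product: 18 (2S)-flavanone hexabenzyl ether
Conditions: Dess–Martin periodinane (1.5 equiv), pyridine, CH2Cl2, 0 °C to rt
Reagents that add atoms: none
Why: Dess–Martin oxidation of a secondary benzylic alcohol under buffered conditions; both C4 epimers should converge on the ketone with no base or strong acid present that could open ring C and scramble C2.

Step 12
Reactants: 18 (2S)-flavanone hexabenzyl ether
Product: 19 (2S)-5,7-dihydroxy-2-{4-hydroxy-3-[2-hydroxy-5-(5,7-dihydroxy-4-oxo-4H-chromen-2-yl)phenyl]phenyl}chroman-4-one (target)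
Conditions: BCl3 (15 equiv), C6HMe5 (20 equiv), CH2Cl2, −78 °C; aqueous work-up
Reagents that add atoms: none
Why: Lewis-acid cleavage of aryl benzyl ethers with BCl3 and pentamethylbenzene as a non-basic cation scavenger; benzyl cations should be trapped before they C-benzylate the phloroglucinol rings, and −78 °C should preserve C2.

**Compound list**

1 | 4-hydroxy-3-iodobenzaldehyde | O=Cc1ccc(O)c(I)c1 | starting material
2 | benzyl bromide | BrCc1ccccc1 | starting material
3 | 4-(benzyloxy)-3-iodobenzaldehyde | O=Cc1ccc(OCc2ccccc2)c(I)c1 | intermediate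
4 | 4-(benzyloxy)-3-(4,4,5,5-tetramethyl-1,3,2-dioxaborolan-2-yl)benzaldehyde | O=Cc1ccc(OCc2ccccc2)c(B2OC(C)(C)C(C)(C)O2)c1 | intermediate
5 | 2,4,6-trihydroxyacetophenone | CC(=O)c1c(O)cc(O)cc1O | starting material
6 | 2-hydroxy-4,6-bis(benzyloxy)acetophenone | CC(=O)c1c(O)cc(OCc2ccccc2)cc1OCc1ccccc1 | intermediate
7 | (E)-1-[2-hydroxy-4,6-bis(benzyloxy)phenyl]-3-[4-(benzyloxy)-3-iodophenyl]prop-2-en-1-one | O=C(/C=C/c1ccc(OCc2ccccc2)c(I)c1)c1c(O)cc(OCc2ccccc2)cc1OCc1ccccc1 | intermediate
8 | 4',5,7-tris(benzyloxy)-3'-iodoflavone | O=c1cc(-c2ccc(OCc3ccccc3)c(I)c2)oc2cc(OCc3ccccc3)cc(OCc3ccccc3)c12 | intermediate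
9 | 4-(benzyloxy)-3-{2-(benzyloxy)-5-[5,7-bis(benzyloxy)-4-oxo-4H-chromen-2-yl]phenyl}benzaldehyde | O=Cc1ccc(OCc2ccccc2)c(-c2cc(-c3cc(=O)c4c(OCc5ccccc5)cc(OCc5ccccc5)cc4o3)ccc2OCc2ccccc2)c1 | intermediate
10 | 5,7-bis(benzyloxy)-2-{4-(benzyloxy)-3-[2-(benzyloxy)-5-vinylphenyl]phenyl}-4H-chromen-4-one | C=Cc1ccc(OCc2ccccc2)c(-c2cc(-c3cc(=O)c4c(OCc5ccccc5)cc(OCc5ccccc5)cc4o3)ccc2OCc2ccccc2)c1 | intermediate
11 | 2,4,6-trihydroxybenzaldehyde | O=Cc1c(O)cc(O)cc1O | starting material
12 | 2-hydroxy-4,6-bis(benzyloxy)benzaldehyde | O=Cc1c(O)cc(OCc2ccccc2)cc1OCc1ccccc1 | intermediate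
13 | trimethyl orthoformate | COC(OC)OC | starting material
14 | 3,5-bis(benzyloxy)-2-(dimethoxymethyl)phenol (dimethyl acetal of 12) | COC(OC)c1c(O)cc(OCc2ccccc2)cc1OCc1ccccc1 | intermediate
15 | 3,5-bis(benzyloxy)-6-(methoxymethylene)cyclohexa-2,4-dien-1-one (4-methoxy ortho-quinone methide, reacting as its O-protonated form) | COC=C1C(=O)C=C(OCc2ccccc2)C=C1OCc1ccccc1 | intermediate
16 | (2S,4S)-5,7-bis(benzyloxy)-2-{4-(benzyloxy)-3-[2-(benzyloxy)-5-(5,7-bis(benzyloxy)-4-oxo-4H-chromen-2-yl)phenyl]phenyl}-4-methoxychroman (2,4-cis) | CO[C@H]1C[C@@H](c2ccc(OCc3ccccc3)c(-c3cc(-c4cc(=O)c5c(OCc6ccccc6)cc(OCc6ccccc6)cc5o4)ccc3OCc3ccccc3)c2)Oc2cc(OCc3ccccc3)cc(OCc3ccccc3)c21 | intermediate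
17 | (2S)-5,7-bis(benzyloxy)-2-{4-(benzyloxy)-3-[2-(benzyloxy)-5-(5,7-bis(benzyloxy)-4-oxo-4H-chromen-2-yl)phenyl]phenyl}chroman-4-ol (C4 epimers, C4 left undefined) | OC1C[C@@H](c2ccc(OCc3ccccc3)c(-c3cc(-c4cc(=O)c5c(OCc6ccccc6)cc(OCc6ccccc6)cc5o4)ccc3OCc3ccccc3)c2)Oc2cc(OCc3ccccc3)cc(OCc3ccccc3)c21 | intermediate
18 | (2S)-5,7-bis(benzyloxy)-2-{4-(benzyloxy)-3-[2-(benzyloxy)-5-(5,7-bis(benzyloxy)-4-oxo-4H-chromen-2-yl)phenyl]phenyl}chroman-4-one | O=C1C[C@@H](c2ccc(OCc3ccccc3)c(-c3cc(-c4cc(=O)c5c(OCc6ccccc6)cc(OCc6ccccc6)cc5o4)ccc3OCc3ccccc3)c2)Oc2cc(OCc3ccccc3)cc(OCc3ccccc3)c21 | intermediate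
19 | (2S)-5,7-dihydroxy-2-{4-hydroxy-3-[2-hydroxy-5-(5,7-dihydroxy-4-oxo-4H-chromen-2-yl)phenyl]phenyl}chroman-4-one | O=C1C[C@@H](c2ccc(O)c(-c3cc(-c4cc(=O)c5c(O)cc(O)cc5o4)ccc3O)c2)Oc2cc(O)cc(O)c21 | target

**Step count**

Total: 12 steps. Longest linear sequence: 9 steps (1, 4, 5, 6, 7, 9, 10, 11, 12 from compound 1; equally 3, 4, 5, 6, 7, 9, 10, 11, 12 from compound 5).

**Steps most likely to fail**

Step 9 (proposed new method). Three processes may defeat it: facial selectivity may be poor; the basic flavone carbonyl of 10 may tie up the acid; and Friedel–Crafts attack of the cationic intermediate on ring A of 12 or 16, or re-ionisation at C2, may outrun or undo the cycloaddition. The fallback uses the known bifunctional-thiourea oxa-Michael route to flavanones. It sets out from acetophenone 6 and aldehyde 9 and returns to the route at flavanone 18, bypassing steps 7 to 11. The dianion of 6 (LiN(SiMe3)2, THF, −78 °C) is C-acylated with di-tert-butyl dicarbonate to give tert-butyl 3-[2,4-bis(benzyloxy)-6-hydroxyphenyl]-3-oxopropanoate F1. Knoevenagel condensation of this β-keto ester with 9 (piperidine, AcOH, toluene) gives tert-butyl 2-[2,4-bis(benzyloxy)-6-hydroxybenzoyl]-3-aryl-prop-2-enoate F2, in which the aryl group is the biaryl flavone residue of 9. A cinchona-alkaloid thiourea (the quinine- or quinidine-derived pseudoenantiomer that leads to 2S) should then catalyse intramolecular oxa-Michael addition of the phenol to give tert-butyl (2S)-4-oxoflavan-3-carboxylate hexabenzyl ether F3. Warming with TsOH in toluene should remove the tert-butyl ester with decarboxylation and give 18.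

Step 10. Ionisation at C4 may end in loss of the C3 proton (flav-3-ene formation) or in Friedel–Crafts self-condensation through ring A instead of capture by water. The fallback sets out from 16 and returns at 18 without passing through the free alcohol. DDQ in CH2Cl2/pH 7 buffer at 0 °C should abstract hydride from C4, the most electron-rich benzylic C–H (flanked by the methoxy group and the trioxygenated ring A). Hydrolysis of the resulting methoxy-oxocarbenium ion gives the ketone directly; this is the known oxidative manifold of electron-rich benzylic ethers. The fallback makes no compound outside the compound list (F0).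

Step 12. Lewis-acid-induced opening of ring C at the O1–C2 bond would erode the C2 configuration, and six-fold cleavage may stall at partly benzylated stages. The fallback sets out from 18 and returns at 19 by catalytic hydrogenolysis (H2 at 1 atm, Pd(OH)2/C or Pd/C, THF/MeOH, rt), a neutral method long used for benzylated flavones and flavanones. The reaction is to be stopped at full debenzylation, before the flavone C2=C3 bond or the benzylic C2–O bond is reduced. The fallback makes no compound outside the compound list (F0).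

Further compounds
F1 | step 9 | tert-butyl 3-[2,4-bis(benzyloxy)-6-hydroxyphenyl]-3-oxopropanoate | CC(C)(C)OC(=O)CC(=O)c1c(O)cc(OCc2ccccc2)cc1OCc1ccccc1
F2 | step 9 | tert-butyl 2-[2,4-bis(benzyloxy)-6-hydroxybenzoyl]-3-{4-(benzyloxy)-3-[2-(benzyloxy)-5-(5,7-bis(benzyloxy)-4-oxo-4H-chromen-2-yl)phenyl]phenyl}prop-2-enoate (E/Z mixture) | CC(C)(C)OC(=O)C(=Cc1ccc(OCc2ccccc2)c(-c2cc(-c3cc(=O)c4c(OCc5ccccc5)cc(OCc5ccccc5)cc4o3)ccc2OCc2ccccc2)c1)C(=O)c1c(O)cc(OCc2ccccc2)cc1OCc1ccccc1
F3 | step 9 | tert-butyl (2S)-5,7-bis(benzyloxy)-2-{4-(benzyloxy)-3-[2-(benzyloxy)-5-(5,7-bis(benzyloxy)-4-oxo-4H-chromen-2-yl)phenyl]phenyl}-4-oxochroman-3-carboxylate (C3 epimerisable, left undefined) | CC(C)(C)OC(=O)C1C(=O)c2c(OCc3ccccc3)cc(OCc3ccccc3)cc2O[C@@H]1c1ccc(OCc2ccccc2)c(-c2cc(-c3cc(=O)c4c(OCc5ccccc5)cc(OCc5ccccc5)cc4o3)ccc2OCc2ccccc2)c1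
F0 | step 10 | none | none
F0 | step 12 | none | none
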